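**Strategy.** Everything rests on cutting ring A at the bond between its C1 ketone carbon and the spiro carbon, the ring atom that carries both dioxanone oxygens and lies between that ketone and CH(prenyl). Such a carbon cannot aromatise, so ring A is what a dienylketene gives on closing onto a ketene-acetal carbon. One thermolysis opens a 4-silyloxy-2-tert-butoxycyclobutenone and closes ring A, making the C1–spiro bond and the spiro centre, with CH(prenyl) following on hydrolysis. The precursor is the resolved Claisen/Diels–Alder cage whose bridgehead oxygen and carboxyl are tied into a 2-alkylidene-1,3-dioxan-4-one carrying prenyl and the cyclobutenone on the exocyclic carbon.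

Key step: step 14

Remark 1: the cage needs four adjacent ring oxygens, one more than a gallate offers, so a 2,3,4-trihydroxybenzoate (assumed commercial) is used and the fourth oxygen is added by Teuber oxidation.

Remark 2: the cyclobutenone carbinol carbon becomes trigonal in the key step, so its configuration is left undefined and both epimers are used. The cyclobutenol is carried as a triethylsilyl ether and the cage hydroxyl as a 4-methoxybenzyl (PMB) ether. The alkoxy-for-hydrogen exchange is done on the squarate before coupling, so no hydride meets the cage ketone.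

Step 1
Reactants: 1 2-methylbut-3-en-2-ol
Product: 2 tert-butyl 2-methylbut-3-en-2-yl carbonate
Conditions: n-BuLi, THF, −78 °C; Boc2O, −78 → 0 °C; aq. NH4Cl
Reagents that add atoms: di-tert-butyl dicarbonate, CC(C)(C)OC(=O)OC(=O)OC(C)(C)C
Why: Acylation of the lithium tert-alkoxide with Boc2O should give the mixed tert-butyl carbonate that serves as the ionisable allyl donor.

Step 2
Reactants: 3 methyl 2,3,4-trihydroxybenzoate; 2 tert-butyl 2-methylbut-3-en-2-yl carbonate
Product: 4 methyl 2-hydroxy-3,4-bis[(2-methylbut-3-en-2-yl)oxy]benzoate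
Conditions: 2 (2.2 equiv), Pd(PPh3)4 (5 mol %), THF, 0 → 5 °C, argon
Reagents that add atoms: none
Why: Tsuji–Trost O-allylation, in which the phenoxides attack the more substituted terminus of the 1,1-dimethylallyl palladium complex to give the tertiary ethers at O4 and O3, while the 2-hydroxyl, hydrogen-bonded to the ester, should stay free.

Step 3
Reactants: 4 methyl 2-hydroxy-3,4-bis[(2-methylbut-3-en-2-yl)oxy]benzoate
Product: 6 methyl 2,5-dihydroxy-3,4-bis[(2-methylbut-3-en-2-yl)oxy]benzoate, via para-quinone 5 (not isolated)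
Conditions: (KSO3)2NO (2.5 equiv), KH2PO4 buffer, acetone/H2O, 0 °C → rt; then aq. Na2S2O4, EtOAc
Reagents that add atoms: potassium nitrosodisulfonate, [K+].[K+].[O]N(S(=O)(=O)[O-])S(=O)(=O)[O-]
Why: Teuber oxidation, in which the nitroxyl radical oxidises the phenol at its free para position to the para-quinone, which dithionite reduces in the same work-up to the hydroquinone carrying the fourth ring oxygen.

Step 4
Reactants: 6 methyl 2,5-dihydroxy-3,4-bis[(2-methylbut-3-en-2-yl)oxy]benzoate
Product: 7 methyl 2-hydroxy-5-[(4-methoxybenzyl)oxy]-3,4-bis[(2-methylbut-3-en-2-yl)oxy]benzoate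
Conditions: 4-MeOC6H4CH2Cl (1.05 equiv), K2CO3, Bu4NI (cat.), DMF, rt, argon
Reagents that add atoms: 4-methoxybenzyl chloride, COc1ccc(CCl)cc1
Why: Williamson etherification, in which the 5-hydroxyl is alkylated because the 2-hydroxyl is tied up in a hydrogen bond to the ester, as in gentisate alkylations.

Step 5
Reactants: 7 methyl 2-hydroxy-5-[(4-methoxybenzyl)oxy]-3,4-bis[(2-methylbut-3-en-2-yl)oxy]benzoate; 8 5-methylhex-4-enoic acid
Product: 10 methyl 5-[(4-methoxybenzyl)oxy]-2-[(5-methylhex-4-enoyl)oxy]-3,4-bis[(2-methylbut-3-en-2-yl)oxy]benzoate, via acid chloride 9 (not isolated)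
Conditions: 8, (COCl)2, DMF (cat.), CH2Cl2, 0 °C → rt, evaporate; then 7, Et3N, DMAP (0.2 equiv), CH2Cl2, 0 → 35 °C
Reagents that add atoms: none
Why: DMAP-catalysed acylation of the chelated phenol by the acid chloride, which places the acyl group on the future bridgehead oxygen now and so avoids a later esterification of a tertiary cage alcohol.

Step 6
Reactants: 10 methyl 5-[(4-methoxybenzyl)oxy]-2-[(5-methylhex-4-enoyl)oxy]-3,4-bis[(2-methylbut-3-en-2-yl)oxy]benzoate
Product: 12 racemic cage diester, via Claisen dienone 11 (not isolated)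
Conditions: toluene (0.05 M, degassed), 110 °C, sealed tube
Reagents that add atoms: none
Why: Aromatic Claisen rearrangement should move the dimethylallyl group from O4 (para to the ester, the more electron-poor ether) to C3 as a prenyl group, and the 2,4-dienone is then trapped by intramolecular Diels–Alder addition of the vinyl group of the remaining ether, whose two-atom tether allows only one relative configuration at the four new stereocentres (racemate).

Step 7
Reactants: 12 racemic cage diester
Product: 13 cage diester as the single enantiomer of the target series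
Conditions: preparative HPLC, amylose tris(3,5-dimethylphenylcarbamate) phase, hexane/i-PrOH
Reagents that add atoms: none
Why: Chromatographic resolution of the rigid, UV-active cage on a polysaccharide chiral stationary phase, with the wanted enantiomer to be identified by anomalous-dispersion X-ray analysis.

Step 8
Reactants: 13 cage diester, single enantiomer
Product: 14 cage acid (bridgehead 5-methylhex-4-enoate, PMB ether)
Conditions: Me3SnOH (8 equiv), 1,2-dichloroethane, 70 °C; 5% aq. HCl wash
Reagents that add atoms: trimethyltin hydroxide, C[Sn](C)(C)O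
Why: Me3SnOH hydrolyses methyl esters under nearly neutral conditions and should leave the tertiary bridgehead ester, whose carbonyl is shielded by the cage, untouched.

Step 9
Reactants: 15 di-tert-butyl squarate
Product: 16 2,3-di-tert-butoxy-4-hydroxycyclobut-2-en-1-one (racemic)
Conditions: LiAlH(OtBu)3 (1.05 equiv), THF, −78 → −40 °C; aq. KNaC4H4O6
Reagents that add atoms: none
Why: The bulky hydride adds once to a squarate carbonyl and stops because the remaining carbonyl is a vinylogous ester, which is the known first stage of semisquarate synthesis.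

Step 10
Reactants: 16 2,3-di-tert-butoxy-4-hydroxycyclobut-2-en-1-one
Product: 17 2,3-di-tert-butoxy-4-(triethylsilyloxy)cyclobut-2-en-1-one (racemic)
Conditions: Et3SiCl, imidazole, CH2Cl2, 0 °C
Reagents that add atoms: chlorotriethylsilane, CC[Si](Cl)(CC)CC
Why: Standard silylation under basic conditions protects the secondary hydroxyl without exposing the acid-sensitive hydroxycyclobutenone to acid.

Step 11
Reactants: 14 cage acid; 17 2,3-di-tert-butoxy-4-(triethylsilyloxy)cyclobut-2-en-1-one
Product: 20 bis-silylated aldol acid (diastereomer mixture), via dilithium aldolate 18 (not isolated), via triethylsilyl ester 19 (not isolated)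
Conditions: LiN(iPr)2 (2.3 equiv), THF, −78 °C; 17 (1.3 equiv), −78 °C; Et3SiOTf (2.6 equiv), 2,6-lutidine, −78 → −40 °C; aq. NaHCO3, then pH 5 buffer
Reagents that add atoms: triethylsilyl trifluoromethanesulfonate, CC[Si](CC)(CC)OS(=O)(=O)C(F)(F)F
Why: Aldol addition of the ester enolate (generated as the carboxylate dianion, which cannot undergo Dieckmann closure) to the cyclobutenone carbonyl of 17, held by silylation of the alkoxide; the new stereocentres form as a mixture that is carried on because each of them becomes trigonal later.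

Step 12
Reactants: 20 bis-silylated aldol acid
Product: 21 cyclobutenone acid (4-triethylsilyloxy-2-tert-butoxy-3-H cyclobutenone, epimer mixture)
Conditions: 0.2 M HCl, THF/H2O, 0 °C
Reagents that add atoms: none
Why: Allylic 1,3-transposition of the Stork–Danheiser type: the less hindered secondary silyl ether is hydrolysed first, its hydroxyl ionises with help from the tert-butoxy group across the ring, and the alkoxycyclobutenyl cation loses the tert-butyl cation to form the carbonyl, while the neopentyl-like tertiary silyl ether should survive.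

Step 13
Reactants: 21 cyclobutenone acid
Product: 23 alkylidene dioxanone silyloxycyclobutenone, via acid chloride 22 (not isolated)
Conditions: 1-chloro-N,N,2-trimethylprop-1-en-1-amine, CH2Cl2, 0 °C; then iPr2NEt, 0 °C → rt; filtration through Et3N-deactivated silica
Reagents that add atoms: none
Why: Neighbouring-group ring closure of the kind known for O-acylsalicyloyl chlorides: the ester carbonyl oxygen, held syn-coplanar to the acyl chloride, attacks it to form the 4-oxo-1,3-dioxan-2-ylium ion, and the amine removes the only α-proton to give the ketene acylal with the bulky cyclobutenyl group on the side of the lactone oxygen, away from the cage bridgehead.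

Step 14
Reactants: 23 alkylidene dioxanone silyloxycyclobutenone
Product: 26 spirolactone with tert-butoxy ring A (PMB ether), via dienylketene 24 (not isolated), via silyl dienol ether 25 (not isolated)
Conditions: toluene (0.01 M), 110 °C, argon; then HF·pyridine, pyridine, THF, 0 °C
Reagents that add atoms: none
Why: Proposed new method: heat opens the cyclobutenone by conrotatory 4π ring opening with the silyloxy group rotating outward, which places the alkylidene dioxanone next to the ketene in dienylketene 24; the ketene carbon then bonds to the dioxygenated alkene carbon by 6π electrocyclisation to give the non-aromatisable silyl dienol ether 25, which buffered HF hydrolyses to the ketone. The closest known reaction type is the Moore rearrangement of 4-alkenyl-4-hydroxy- or 4-silyloxycyclobutenones to hydroquinones, in which the closing terminus carries hydrogen; closure onto a ketene acylal carbon is not documented, but a pericyclic closure does not need matched polarity at the two bonding carbons and is driven by release of four-ring strain. Ring A (six-membered) is closed by thermal disrotatory 6π electrocyclisation that forms the bond between the C1 ketone carbon and the spiro carbon. The spiro centre is set by the face of the exocyclic alkene that the ketene carbon reaches: the prenylated quaternary cage carbon beside the bridgehead oxygen blocks one face, so bonding should occur on the face of the tetrahydrofuran CH; CH(prenyl) is set on protonation of the dienol ether and can equilibrate through the enol to the epimer with prenyl away from the cage ether oxygen. The step needs outward rotation of the oxygen substituent and closure in preference to other ketene reactions, which the donor silyloxy group (torquoselectivity), the absence of free hydroxyl groups and the s-cis arrangement enforced by the tetrasubstituted alkene should secure.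

Step 15
Reactants: 26 spirolactone with tert-butoxy ring A (PMB ether)
Product: 27 hydroxy-enedione spirolactone (free cage hydroxyl)
Conditions: CF3CO2H/CH2Cl2 (1:4), 1,3-dimethoxybenzene (10 equiv), 0 °C
Reagents that add atoms: none
Why: Acidolysis, in which the tert-butyl enol ether (a vinylogous ester) and the PMB ether both cleave by loss of stabilised carbocations, released as isobutene and trapped by the arene, whereas the spiro acylal next to a ketone and the prenyl groups should survive the short cold exposure.

Step 16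
Reactants: 27 hydroxy-enedione spirolactone; 28 3-methylbut-2-enal
Product: 30 CNP0222516.1, via oxatriene 29 (not isolated)
Conditions: ethylenediammonium diacetate (10 mol %), 28 (2 equiv), CH2Cl2, rt
Reagents that add atoms: none
Why: Knoevenagel condensation at C3 of the 2-hydroxy-ene-1,4-dione (a vinylogous acid) followed by oxa-6π electrocyclisation through the C2 oxygen, the formal [3+3] annulation known for 2-hydroxyquinones, which keeps the conjugated ene-dione; the buffered medium lets CH(prenyl) settle in the more stable configuration.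

**Compound list**

1 | 2-methylbut-3-en-2-ol | CC(C)(O)C=C | starting material
2 | tert-butyl 2-methylbut-3-en-2-yl carbonate | CC(C)(C)OC(=O)OC(C)(C)C=C | intermediate
3 | methyl 2,3,4-trihydroxybenzoate | COC(=O)c1ccc(O)c(O)c1O | starting material
4 | methyl 2-hydroxy-3,4-bis[(2-methylbut-3-en-2-yl)oxy]benzoate | COC(=O)c1ccc(OC(C)(C)C=C)c(OC(C)(C)C=C)c1O | intermediate
5 | para-quinone: methyl 4,5-bis[(2-methylbut-3-en-2-yl)oxy]-3,6-dioxocyclohexa-1,4-diene-1-carboxylate | COC(=O)C1=CC(=O)C(OC(C)(C)C=C)=C(OC(C)(C)C=C)C1=O | intermediate (not isolated)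
6 | methyl 2,5-dihydroxy-3,4-bis[(2-methylbut-3-en-2-yl)oxy]benzoate | COC(=O)c1cc(O)c(OC(C)(C)C=C)c(OC(C)(C)C=C)c1O | intermediate
7 | methyl 2-hydroxy-5-[(4-methoxybenzyl)oxy]-3,4-bis[(2-methylbut-3-en-2-yl)oxy]benzoate | COC(=O)c1cc(OCc2ccc(OC)cc2)c(OC(C)(C)C=C)c(OC(C)(C)C=C)c1O | intermediate
8 | 5-methylhex-4-enoic acid | CC(C)=CCCC(=O)O | starting material
9 | 5-methylhex-4-enoyl chloride | CC(C)=CCCC(=O)Cl | intermediate (not isolated)
10 | methyl 5-[(4-methoxybenzyl)oxy]-2-[(5-methylhex-4-enoyl)oxy]-3,4-bis[(2-methylbut-3-en-2-yl)oxy]benzoate | COC(=O)c1cc(OCc2ccc(OC)cc2)c(OC(C)(C)C=C)c(OC(C)(C)C=C)c1OC(=O)CCC=C(C)C | intermediate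
11 | Claisen dienone: methyl 5-[(4-methoxybenzyl)oxy]-2-[(5-methylhex-4-enoyl)oxy]-3-(3-methylbut-2-enyl)-3-[(2-methylbut-3-en-2-yl)oxy]-4-oxocyclohexa-1,5-diene-1-carboxylate (racemic) | COC(=O)C1=C(OC(=O)CCC=C(C)C)C(CC=C(C)C)(OC(C)(C)C=C)C(=O)C(OCc2ccc(OC)cc2)=C1 | intermediate (not isolated)
12 | racemic cage diester: bicyclo[2.2.2]octenone with fused 2,2-dimethyltetrahydrofuran; CO2Me on the alkene carbon, 5-methylhex-4-enoyloxy on the adjacent bridgehead, PMB-oxy on the α-keto bridgehead, prenyl on the ether-bearing quaternary carbon (equal amounts of the drawn enantiomer and its mirror image) | COC(=O)C1=C[C@]2(OCc3ccc(OC)cc3)C[C@H]4C(C)(C)O[C@@](CC=C(C)C)(C2=O)[C@@]14OC(=O)CCC=C(C)C | intermediate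
13 | cage diester, single enantiomer (cage configuration of the target) | COC(=O)C1=C[C@]2(OCc3ccc(OC)cc3)C[C@H]4C(C)(C)O[C@@](CC=C(C)C)(C2=O)[C@@]14OC(=O)CCC=C(C)C | intermediate
14 | cage acid: as 13 with CO2H in place of CO2Me | OC(=O)C1=C[C@]2(OCc3ccc(OC)cc3)C[C@H]4C(C)(C)O[C@@](CC=C(C)C)(C2=O)[C@@]14OC(=O)CCC=C(C)C | intermediate
15 | di-tert-butyl squarate | CC(C)(C)OC1=C(OC(C)(C)C)C(=O)C1=O | starting material
16 | 2,3-di-tert-butoxy-4-hydroxycyclobut-2-en-1-one (racemic) | CC(C)(C)OC1=C(OC(C)(C)C)C(=O)C1O | intermediate
17 | 2,3-di-tert-butoxy-4-(triethylsilyloxy)cyclobut-2-en-1-one (racemic) | CC[Si](CC)(CC)OC1C(=O)C(OC(C)(C)C)=C1OC(C)(C)C | intermediate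
18 | dilithium aldolate of 14 and 17 (new centres as mixture) | [Li+].[Li+].[O-]C(=O)C1=C[C@]2(OCc3ccc(OC)cc3)C[C@H]4C(C)(C)O[C@@](CC=C(C)C)(C2=O)[C@@]14OC(=O)C(CC=C(C)C)C5([O-])C(OC(C)(C)C)=C(OC(C)(C)C)C5O[Si](CC)(CC)CC | intermediate (not isolated)
19 | triethylsilyl ester of 20 (new centres as mixture) | CC[Si](CC)(CC)OC(=O)C1=C[C@]2(OCc3ccc(OC)cc3)C[C@H]4C(C)(C)O[C@@](CC=C(C)C)(C2=O)[C@@]14OC(=O)C(CC=C(C)C)C5(O[Si](CC)(CC)CC)C(OC(C)(C)C)=C(OC(C)(C)C)C5O[Si](CC)(CC)CC | intermediate (not isolated)
20 | bis-silylated aldol acid: cage acid whose bridgehead ester carries at its α-carbon prenyl and a 2,3-di-tert-butoxy-1,4-bis(triethylsilyloxy)cyclobut-2-en-1-yl group (new centres as mixture) | OC(=O)C1=C[C@]2(OCc3ccc(OC)cc3)C[C@H]4C(C)(C)O[C@@](CC=C(C)C)(C2=O)[C@@]14OC(=O)C(CC=C(C)C)C5(O[Si](CC)(CC)CC)C(OC(C)(C)C)=C(OC(C)(C)C)C5O[Si](CC)(CC)CC | intermediate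
21 | cyclobutenone acid: as 20 with a 3-tert-butoxy-4-oxo-1-(triethylsilyloxy)cyclobut-2-en-1-yl group (two undefined centres) | OC(=O)C1=C[C@]2(OCc3ccc(OC)cc3)C[C@H]4C(C)(C)O[C@@](CC=C(C)C)(C2=O)[C@@]14OC(=O)C(CC=C(C)C)C5(O[Si](CC)(CC)CC)C=C(OC(C)(C)C)C5=O | intermediate
22 | acid chloride of 21 | ClC(=O)C1=C[C@]2(OCc3ccc(OC)cc3)C[C@H]4C(C)(C)O[C@@](CC=C(C)C)(C2=O)[C@@]14OC(=O)C(CC=C(C)C)C5(O[Si](CC)(CC)CC)C=C(OC(C)(C)C)C5=O | intermediate (not isolated)
23 | alkylidene dioxanone silyloxycyclobutenone: cage-fused 2-alkylidene-1,3-dioxan-4-one, exocyclic carbon bearing prenyl (cis to the ether oxygen) and the 4-silyloxy-2-tert-butoxycyclobutenone (cis to the lactone oxygen); carbinol carbon undefined, PMB ether on the cage | CC(C)=CC/C(=C1/OC(=O)C2=C[C@]3(OCc6ccc(OC)cc6)C[C@H]4C(C)(C)O[C@@](CC=C(C)C)(C3=O)[C@@]24O1)C5(O[Si](CC)(CC)CC)C=C(OC(C)(C)C)C5=O | intermediate (precursor of the key step)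
24 | dienylketene (silyloxy group outward) | CC(C)=CC/C(=C1/OC(=O)C2=C[C@]3(OCc6ccc(OC)cc6)C[C@H]4C(C)(C)O[C@@](CC=C(C)C)(C3=O)[C@@]24O1)/C(O[Si](CC)(CC)CC)=C\C(OC(C)(C)C)=C=O | intermediate (not isolated)
25 | silyl dienol ether of 26 | CC(C)=CCC1=C(O[Si](CC)(CC)CC)C=C(OC(C)(C)C)C(=O)[C@@]12OC(=O)C3=C[C@]4(OCc6ccc(OC)cc6)C[C@H]5C(C)(C)O[C@@](CC=C(C)C)(C4=O)[C@@]35O2 | intermediate (not isolated)
26 | spirolactone with tert-butoxy ring A, PMB ether: spiro carbon with the C1 ketone on the face of the tetrahydrofuran CH, ring-A prenyl cis to the lactone oxygen | CC(C)=CC[C@H]1C(=O)C=C(OC(C)(C)C)C(=O)[C@@]12OC(=O)C3=C[C@]4(OCc6ccc(OC)cc6)C[C@H]5C(C)(C)O[C@@](CC=C(C)C)(C4=O)[C@@]35O2 | intermediate (product of the key step)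
27 | hydroxy-enedione spirolactone (2-hydroxy ring A, free cage hydroxyl) | CC(C)=CC[C@H]1C(=O)C=C(O)C(=O)[C@@]12OC(=O)C3=C[C@]4(O)C[C@H]5C(C)(C)O[C@@](CC=C(C)C)(C4=O)[C@@]35O2 | intermediate
28 | 3-methylbut-2-enal | CC(C)=CC=O | starting material
29 | oxatriene: ring-A trione with a 3-methylbut-2-enylidene group at C3 | CC(C)=CC[C@H]1C(=O)C(=CC=C(C)C)C(=O)C(=O)[C@@]12OC(=O)C3=C[C@]4(O)C[C@H]5C(C)(C)O[C@@](CC=C(C)C)(C4=O)[C@@]35O2 | intermediate (not isolated)
30 | CNP0222516.1 | CC(C)=CC[C@H]1C(=O)C2=C(OC(C)(C)C=C2)C(=O)[C@@]12OC(=O)C1=C[C@]3(O)C[C@H]4C(C)(C)O[C@@](CC=C(C)C)(C3=O)[C@@]14O2 | target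

**Totals.** 16 steps; longest linear sequence 14 steps (steps 1–8 and 11–16).

**Steps most likely to fail**

1. Step 14 (Proposed new method). The hindered, polarity-mismatched alkene terminus may close too slowly, so that the ketene is diverted into [2+2] addition to a prenyl alkene or into oligomerisation. Closure may also occur on both faces. Enolisation at CH(prenyl) may expel the lactone carboxylate and aromatise ring A to a quinone. Fallback with known chemistry, from 13 to 27: LiOH in aqueous THF/MeOH at 40 °C cleaves both esters of 13 to the cage hydroxy acid F1. Commercial 2,6-dimethoxy-1,4-benzoquinone is half-hydrolysed (aq. NaOH, then acid) to 2-hydroxy-6-methoxy-1,4-benzoquinone F2. Its lithium salt (LiH, DMSO) is C-alkylated at C3 with prenyl bromide to the prenyl hydroxyquinone F3, the alkylation that turns lawsone into lapachol. EDC hydrochloride with catalytic DMAP joins the carboxyl of F1 to the acidic hydroxyl of F3 and gives the acyloxyquinone F4. With catalytic camphorsulfonic acid the bridgehead hydroxyl should add to the acyloxy-bearing quinone carbon (intramolecular oxa-Michael addition, six-membered ring), and ketonisation gives the methoxy ring-A spirolactone PMB ether F5. CF3CO2H with 1,3-dimethoxybenzene removes the PMB group to give the methoxy ring-A spirolactone alcohol F6, and 0.5 M aq. HCl in THF hydrolyses the vinylogous methyl ester to 27, from where step 16 follows.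

2. Step 13. Proton loss from the crowded acyloxonium ion may be outrun by cleavage of the bond to the silyloxy-bearing carbon (retro-aldol-type fragmentation) or by return of chloride, and the ketene acylal may hydrolyse during isolation. Fallback, from 21 to 23 in two separate stages: the acid chloride 22 is made as before but quenched with methanol and pyridine at −20 °C, which should capture the cyclic cation as the isolable cyclic ortho ester F7 (a 2-methoxy-1,3-dioxan-4-one). Methanol is then eliminated with Me3SiOTf and iPr2NEt at −78 → 0 °C, the conversion of ortho esters into ketene acetals, to give 23.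

3. Step 11. Addition to the deactivated, hindered cyclobutenone carbonyl may be slow and reversible, so that retro-aldol cleavage or decay of the dianion wins before the alkoxide is silylated. Fallback, from 14 and 15 to 21 with the order of events changed: the dianion of 14 is added to the far more electrophilic squarate 15 and the alkoxide is capped with Et3SiOTf to give the squarate aldol acid F8. NaBH4/CeCl3 in MeOH/THF at −78 °C reduces the cyclobutenone carbonyl to the allylic alcohol F9; here the hydride must discriminate against the cage ketone, which is the price of this order. 0.2 M HCl as in step 12 then ionises the free secondary hydroxyl and gives 21.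

**Further compounds**

F1 | step 14 | cage hydroxy acid (PMB ether) | OC(=O)C1=C[C@]2(OCc3ccc(OC)cc3)C[C@H]4C(C)(C)O[C@@](CC=C(C)C)(C2=O)[C@@]14O
F2 | step 14 | 2-hydroxy-6-methoxy-1,4-benzoquinone | COC1=CC(=O)C=C(O)C1=O
F3 | step 14 | 2-hydroxy-6-methoxy-3-(3-methylbut-2-enyl)-1,4-benzoquinone | COC1=CC(=O)C(CC=C(C)C)=C(O)C1=O
F4 | step 14 | acyloxyquinone (cage acid ester of F3, free bridgehead hydroxyl) | COC1=CC(=O)C(CC=C(C)C)=C(OC(=O)C2=C[C@]3(OCc4ccc(OC)cc4)C[C@H]5C(C)(C)O[C@@](CC=C(C)C)(C3=O)[C@@]25O)C1=O
F5 | step 14 | methoxy ring-A spirolactone PMB ether | CC(C)=CC[C@H]1C(=O)C=C(OC)C(=O)[C@@]12OC(=O)C3=C[C@]4(OCc6ccc(OC)cc6)C[C@H]5C(C)(C)O[C@@](CC=C(C)C)(C4=O)[C@@]35O2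
F6 | step 14 | methoxy ring-A spirolactone alcohol | CC(C)=CC[C@H]1C(=O)C=C(OC)C(=O)[C@@]12OC(=O)C3=C[C@]4(O)C[C@H]5C(C)(C)O[C@@](CC=C(C)C)(C4=O)[C@@]35O2
F7 | step 13 | cyclic ortho ester (2-methoxy-1,3-dioxan-4-one, undefined centres as mixture) | COC1(OC(=O)C2=C[C@]3(OCc6ccc(OC)cc6)C[C@H]4C(C)(C)O[C@@](CC=C(C)C)(C3=O)[C@@]24O1)C(CC=C(C)C)C5(O[Si](CC)(CC)CC)C=C(OC(C)(C)C)C5=O
F8 | step 11 | squarate aldol acid (triethylsilyl ether, undefined centres as mixture) | OC(=O)C1=C[C@]2(OCc3ccc(OC)cc3)C[C@H]4C(C)(C)O[C@@](CC=C(C)C)(C2=O)[C@@]14OC(=O)C(CC=C(C)C)C5(O[Si](CC)(CC)CC)C(OC(C)(C)C)=C(OC(C)(C)C)C5=O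
F9 | step 11 | allylic alcohol from reduction of F8 | OC(=O)C1=C[C@]2(OCc3ccc(OC)cc3)C[C@H]4C(C)(C)O[C@@](CC=C(C)C)(C2=O)[C@@]14OC(=O)C(CC=C(C)C)C5(O[Si](CC)(CC)CC)C(OC(C)(C)C)=C(OC(C)(C)C)C5O
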